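**Assumption:** germacrane numbering is used for locants (C12 = lactone carbonyl, C13 = CH2OAc, C14 and C15 = methyls on C10 and C4). The target is read as 2S,4R,5R,6S,8S with a 1(10)Z olefin. TBS = tert-butyldimethylsilyl; TRIP = 3,3'-bis(2,4,6-triisopropylphenyl)-BINOL hydrogen phosphate.

## Retrosynthetic overview

1. The oxirane is made last, by epoxidation of the strained 4E olefin of a germacra-1(10)Z,4E,7(11)-trien-12,6-olide; the C8 methacrylate and the C2/C13 acetates come from plain acylations.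
2. The ten-membered carbocycle and the 12,6-lactone form together, by Ni/Cr closure of C5–C6 between an (E)-alkenyl iodide and the masked aldehyde of a γ-hydroxybutenolide.
3. The γ-hydroxybutenolide comes from singlet-oxygen dearomatisation of a 2-silyl-3,4-disubstituted furan (Si-bearing carbon becomes C12=O, the C–H carbon becomes the C6 lactol).
4. The side chain is grown on the furan by two catalytic asymmetric propargylations (C8, C2), an Fe-catalysed syn-methylmagnesiation (1(10)Z olefin) and a Zr-catalysed carboalumination–iodination (4E alkenyl iodide).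
5. The furan core comes from furan-3-ylmethanol by retro-Brook C-silylation and C4-lithiation/formylation. Ring order: furan (bought), then butenolide lactol, then carbocycle plus lactone, then oxirane.

## Route

**Step 1**
Reactants: 1 furan-3-ylmethanol
Product: 3 [2-(tert-butyldimethylsilyl)furan-3-yl]methanol, via silyl ether 2 (not isolated)
Conditions: n-BuLi (1.0 eq), THF, −78 °C; TBSCl, 0 °C; then n-BuLi (1.2 eq), HMPA, −78 → −20 °C; H2O
Reagents that add atoms: tert-butyldimethylsilyl chloride, CC(C)(C)[Si](C)(C)Cl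
Why: O-silylation followed by lithiation at C2 triggers a 1,4 O→C silyl shift (retro-Brook rearrangement), which puts silicon on the furan carbon that later becomes the lactone carbonyl and frees the hydroxymethyl group as a directing group.

**Step 2**
Reactants: 3 [2-(tert-butyldimethylsilyl)furan-3-yl]methanol
Product: 5 5-(tert-butyldimethylsilyl)-4-(hydroxymethyl)furan-3-carbaldehyde, via dilithio species 4 (not isolated)
Conditions: n-BuLi (2.2 eq), DME, 0 °C; DMF, −78 °C → rt; H2O
Reagents that add atoms: N,N-dimethylformamide, CN(C)C=O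
Why: Alkoxide-directed ortho-lithiation goes to C4 because C2 is blocked by silicon, and formylation of the aryllithium gives the 3,4-disubstituted furan carrying C13 and C8.

**Step 3**
Reactants: 5 5-(tert-butyldimethylsilyl)-4-(hydroxymethyl)furan-3-carbaldehyde; 6 allenylboronic acid pinacol ester
Product: 7 (1S)-1-[5-(tert-butyldimethylsilyl)-4-(hydroxymethyl)furan-3-yl]but-3-yn-1-ol
Conditions: (S)-TRIP (5 mol %; the enantiomer that directs Si-face attack), 4 Å MS, toluene, 0 °C
Reagents that add atoms: none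
Why: Chiral-phosphoric-acid-catalysed allenylboronate propargylation (SE2' through a catalyst-organised chair transition state) on the aldehyde Si face sets C8 as S; the neighbouring hydroxymethyl group is tolerated.

**Step 4**
Reactants: 7 (1S)-1-[5-(tert-butyldimethylsilyl)-4-(hydroxymethyl)furan-3-yl]but-3-yn-1-ol
Product: 8 3-[(1S)-1-(TBS-oxy)but-3-yn-1-yl]-5-TBS-4-(TBS-oxymethyl)furan
Conditions: TBSCl (2.5 eq), imidazole, DMF, rt
Reagents that add atoms: tert-butyldimethylsilyl chloride, CC(C)(C)[Si](C)(C)Cl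
Why: Silyl ether formation masks both hydroxyls so that later only the C2 alkoxide can direct the carbometallation.

**Step 5**
Reactants: 8 3-[(1S)-1-(TBS-oxy)but-3-yn-1-yl]-5-TBS-4-(TBS-oxymethyl)furan
Product: 10 (5S)-5-(TBS-oxy)-5-[5-TBS-4-(TBS-oxymethyl)furan-3-yl]pent-2-ynal, via lithium acetylide 9 (not isolated)
Conditions: n-BuLi (1.05 eq), THF, −78 °C; DMF; inverse quench into aq. KH2PO4
Reagents that add atoms: N,N-dimethylformamide, CN(C)C=O
Why: Acetylide formylation; the alkyne C–H is far more acidic than the remaining furan C–H, so only the alkyne is metallated.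

**Step 6**
Reactants: 10 (5S)-5-(TBS-oxy)-5-[5-TBS-4-(TBS-oxymethyl)furan-3-yl]pent-2-ynal; 6 allenylboronic acid pinacol ester
Product: 11 (4S,8S)-8-(TBS-oxy)-8-[5-TBS-4-(TBS-oxymethyl)furan-3-yl]octa-1,5-diyn-4-ol
Conditions: (S)-TRIP (10 mol %), 4 Å MS, toluene, −20 °C
Reagents that add atoms: none
Why: A second chiral-phosphoric-acid-catalysed allenylboronate propargylation, again on the Si face, sets C2 as S under catalyst control because C8 is remote.

**Step 7**
Reactants: 11 (4S,8S)-8-(TBS-oxy)-8-[5-TBS-4-(TBS-oxymethyl)furan-3-yl]octa-1,5-diyn-4-ol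
Product: 13 (4S,5Z,8S)-8-(TBS-oxy)-8-[5-TBS-4-(TBS-oxymethyl)furan-3-yl]-6-methyloct-5-en-1-yn-4-ol, via vinylmagnesium species 12 (not isolated)
Conditions: Fe(acac)3 (15 mol %), MeMgBr (5 eq), THF, −78 → 0 °C; H2O
Reagents that add atoms: methylmagnesium bromide, C[Mg]Br
Why: Alkoxide-directed iron-catalysed syn-carbomagnesiation of the propargylic alcohol puts methyl on the distal carbon C10 and magnesium on C1, so protonation gives the 1(10)Z olefin with C2 and C9 cis; the terminal alkyne is protected in situ as its magnesium acetylide and the silyl ether at C8 does not direct.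

**Step 8**
Reactants: 13 (4S,5Z,8S)-8-(TBS-oxy)-8-[5-TBS-4-(TBS-oxymethyl)furan-3-yl]-6-methyloct-5-en-1-yn-4-ol
Product: 15 (1E,4S,5Z,8S)-8-(TBS-oxy)-8-[5-TBS-4-(TBS-oxymethyl)furan-3-yl]-1-iodo-2,6-dimethylocta-1,5-dien-4-ol, via alkenylalane 14 (not isolated)
Conditions: Me3Al (4 eq), Cp2ZrCl2 (0.3 eq), CH2Cl2, 0 °C → rt; then I2, THF, −30 °C; Rochelle salt
Reagents that add atoms: trimethylaluminium, C[Al](C)C; iodine, II
Why: Negishi zirconium-catalysed syn-carboalumination of the terminal alkyne (methyl to C4, aluminium to C5) and iodinolysis with retention give the (E)-alkenyl iodide that defines the 4E geometry.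

**Step 9**
Reactants: 15 (1E,4S,5Z,8S)-8-(TBS-oxy)-8-[5-TBS-4-(TBS-oxymethyl)furan-3-yl]-1-iodo-2,6-dimethylocta-1,5-dien-4-ol
Product: 16 (1E,4S,5Z,8S)-8-(TBS-oxy)-8-[5-TBS-4-(hydroxymethyl)furan-3-yl]-1-iodo-2,6-dimethylocta-1,5-dien-4-ol
Conditions: NH4F (10 eq), MeOH, rt
Reagents that add atoms: none
Why: Selective desilylation; neutral fluoride cleaves the unhindered primary silyl ether much faster than the secondary ether or the furan C–Si bond.

**Step 10**
Reactants: 16 (1E,4S,5Z,8S)-8-(TBS-oxy)-8-[5-TBS-4-(hydroxymethyl)furan-3-yl]-1-iodo-2,6-dimethylocta-1,5-dien-4-ol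
Product: 17 {4-[(1S,3Z,5S,7E)-5-acetoxy-1-(TBS-oxy)-8-iodo-3,7-dimethylocta-3,7-dien-1-yl]-2-TBS-furan-3-yl}methyl acetate
Conditions: Ac2O, pyridine, DMAP (cat.), CH2Cl2, 0 °C → rt
Reagents that add atoms: acetic anhydride, CC(=O)OC(C)=O
Why: DMAP-catalysed esterification of both free hydroxyls installs the C2 and C13 acetates of the target in one operation.

**Step 11**
Reactants: 17 {4-[(1S,3Z,5S,7E)-5-acetoxy-1-(TBS-oxy)-8-iodo-3,7-dimethylocta-3,7-dien-1-yl]-2-TBS-furan-3-yl}methyl acetate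
Product: 19 3-(acetoxymethyl)-4-[(1S,3Z,5S,7E)-5-acetoxy-1-(TBS-oxy)-8-iodo-3,7-dimethylocta-3,7-dien-1-yl]-5-hydroxyfuran-2(5H)-one (both lactol epimers), via furan endoperoxide 18 (not isolated)
Conditions: O2, tetraphenylporphyrin (1 mol %), hν (>500 nm), CH2Cl2, −78 °C; warm to 0 °C; H2O
Reagents that add atoms: oxygen (as singlet oxygen), O=O
Why: [4+2] cycloaddition of singlet oxygen to the electron-rich furan destroys its aromaticity, and the endoperoxide collapses by 1,2-silyl shift and fragmentation so that the silylated carbon becomes the lactone carbonyl C12 and the C–H carbon the C6 lactol, regiospecifically; the two deactivated trisubstituted olefins react far more slowly.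

**Step 12**
Reactants: 19 3-(acetoxymethyl)-4-[(1S,3Z,5S,7E)-5-acetoxy-1-(TBS-oxy)-8-iodo-3,7-dimethylocta-3,7-dien-1-yl]-5-hydroxyfuran-2(5H)-one
Product: 21 (2S,6R,8S)-2,13-diacetoxy-8-(TBS-oxy)germacra-1(10)Z,4E,7(11)-trien-12,6-olide, via seco hydroxy acid 20 (not isolated)
Conditions: CrCl2 (10 eq), NiCl2 (2 mol %), DMSO–THF (3:1), 25 °C, syringe-pump addition to 2 mM; aq. citrate work-up
Reagents that add atoms: none
Why: Proposed new method: the γ-hydroxybutenolide is in ring–chain equilibrium with its (Z)-4-oxo-enoic acid, whose aldehyde (s-trans, hydrogen toward the carboxylate) is captured intramolecularly by the alkenylchromium(III) species formed by Ni(0) insertion into the C–I bond and Ni→Cr transmetallation, on the Re face anti to the C8 silyloxy group that allylic 1,3-strain turns out of the enoate plane, and the resulting cis γ-hydroxy acid lactonises at once, so that the carbocycle, the C6 stereocentre (6R here, 6S in the target after the CIP change) and the butenolide arise together; the closest known chemistry is the Nozaki–Hiyama–Kishi macrocyclisation, NHK additions to lactols that react through their hydroxy-aldehyde form, and indium or Grignard additions to γ-hydroxybutenolides.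

**Step 13**
Reactants: 21 (2S,6R,8S)-2,13-diacetoxy-8-(TBS-oxy)germacra-1(10)Z,4E,7(11)-trien-12,6-olide
Product: 22 (2S,6R,8S)-2,13-diacetoxy-8-hydroxygermacra-1(10)Z,4E,7(11)-trien-12,6-olide
Conditions: HF·pyridine, pyridine, THF, 0 °C → rt
Reagents that add atoms: none
Why: Buffered fluoride desilylation frees the C8 hydroxyl and leaves the acetates, the lactone and the epimerisable C6–H untouched; no epoxide is present yet and C12 is trans to C8, so no translactonisation can occur.

**Step 14**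
Reactants: 22 (2S,6R,8S)-2,13-diacetoxy-8-hydroxygermacra-1(10)Z,4E,7(11)-trien-12,6-olide
Product: 23 (2S,6R,8S)-2,13-diacetoxy-8-(methacryloyloxy)germacra-1(10)Z,4E,7(11)-trien-12,6-olide
Conditions: methacrylic anhydride, DMAP, pyridine, CH2Cl2, 0 °C
Reagents that add atoms: methacrylic anhydride, C=C(C)C(=O)OC(=O)C(C)=C
Why: DMAP-catalysed esterification of the only free hydroxyl installs the C8 methacrylate with retention at C8.

**Step 15**
Reactants: 23 (2S,6R,8S)-2,13-diacetoxy-8-(methacryloyloxy)germacra-1(10)Z,4E,7(11)-trien-12,6-olide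
Product: 24 (2S,4R,5R,6S,8S)-2,13-diacetoxy-4,5-epoxy-8-(methacryloyloxy)germacra-1(10)Z,7(11)-dien-12,6-olide (CNP0268364.3)
Conditions: mCPBA (1.05 eq), NaHCO3, CH2Cl2, −20 → 0 °C
Reagents that add atoms: 3-chloroperoxybenzoic acid, O=C(OO)c1cccc(Cl)c1
Why: Prilezhaev epoxidation; the trans (4E) ring olefin is the strained and most nucleophilic C=C (the 1(10)Z olefin is unstrained and deactivated by the allylic acetate, the two enoates are electron-poor) and is attacked on its exposed outer face, which in 12,6-germacranolides gives the parthenolide-type 4R,5R oxirane and so creates C4 and C5; the bicarbonate buffer prevents acid-induced transannular cyclisation.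

## Compound list

1 | furan-3-ylmethanol | OCc1ccoc1 | starting material
2 | tert-butyl(furan-3-ylmethoxy)dimethylsilane | CC(C)(C)[Si](C)(C)OCc1ccoc1 | intermediate
3 | [2-(tert-butyldimethylsilyl)furan-3-yl]methanol | CC(C)(C)[Si](C)(C)c1occc1CO | intermediate
4 | dilithio species of 3 (O–Li and C4–Li) | [Li]OCc1c([Li])coc1[Si](C)(C)C(C)(C)C | intermediate
5 | 5-(tert-butyldimethylsilyl)-4-(hydroxymethyl)furan-3-carbaldehyde | O=Cc1coc([Si](C)(C)C(C)(C)C)c1CO | intermediate
6 | allenylboronic acid pinacol ester | C=C=CB1OC(C)(C)C(C)(C)O1 | starting material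
7 | (1S)-1-[5-(tert-butyldimethylsilyl)-4-(hydroxymethyl)furan-3-yl]but-3-yn-1-ol | C#CC[C@H](O)c1coc([Si](C)(C)C(C)(C)C)c1CO | intermediate
8 | 3-[(1S)-1-(TBS-oxy)but-3-yn-1-yl]-5-TBS-4-(TBS-oxymethyl)furan | C#CC[C@H](O[Si](C)(C)C(C)(C)C)c1coc([Si](C)(C)C(C)(C)C)c1CO[Si](C)(C)C(C)(C)C | intermediate
9 | lithium acetylide of 8 | [Li]C#CC[C@H](O[Si](C)(C)C(C)(C)C)c1coc([Si](C)(C)C(C)(C)C)c1CO[Si](C)(C)C(C)(C)C | intermediate
10 | (5S)-5-(TBS-oxy)-5-[5-TBS-4-(TBS-oxymethyl)furan-3-yl]pent-2-ynal | O=CC#CC[C@H](O[Si](C)(C)C(C)(C)C)c1coc([Si](C)(C)C(C)(C)C)c1CO[Si](C)(C)C(C)(C)C | intermediate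
11 | (4S,8S)-8-(TBS-oxy)-8-[5-TBS-4-(TBS-oxymethyl)furan-3-yl]octa-1,5-diyn-4-ol | C#CC[C@H](O)C#CC[C@H](O[Si](C)(C)C(C)(C)C)c1coc([Si](C)(C)C(C)(C)C)c1CO[Si](C)(C)C(C)(C)C | intermediate
12 | tris(bromomagnesium) species from 11 (C1–MgBr cis to the new methyl; O–MgBr; acetylide–MgBr) | Br[Mg]C#CC[C@H](O[Mg]Br)/C([Mg]Br)=C(/C)C[C@H](O[Si](C)(C)C(C)(C)C)c1coc([Si](C)(C)C(C)(C)C)c1CO[Si](C)(C)C(C)(C)C | intermediate
13 | (4S,5Z,8S)-8-(TBS-oxy)-8-[5-TBS-4-(TBS-oxymethyl)furan-3-yl]-6-methyloct-5-en-1-yn-4-ol | C#CC[C@H](O)/C=C(/C)C[C@H](O[Si](C)(C)C(C)(C)C)c1coc([Si](C)(C)C(C)(C)C)c1CO[Si](C)(C)C(C)(C)C | intermediate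
14 | (E)-alkenyl(dimethyl)alane from 13 (O–AlMe2; C5–AlMe2) | C[Al](C)/C=C(\C)C[C@H](O[Al](C)C)/C=C(/C)C[C@H](O[Si](C)(C)C(C)(C)C)c1coc([Si](C)(C)C(C)(C)C)c1CO[Si](C)(C)C(C)(C)C | intermediate
15 | (1E,4S,5Z,8S)-8-(TBS-oxy)-8-[5-TBS-4-(TBS-oxymethyl)furan-3-yl]-1-iodo-2,6-dimethylocta-1,5-dien-4-ol | I/C=C(\C)C[C@H](O)/C=C(/C)C[C@H](O[Si](C)(C)C(C)(C)C)c1coc([Si](C)(C)C(C)(C)C)c1CO[Si](C)(C)C(C)(C)C | intermediate
16 | (1E,4S,5Z,8S)-8-(TBS-oxy)-8-[5-TBS-4-(hydroxymethyl)furan-3-yl]-1-iodo-2,6-dimethylocta-1,5-dien-4-ol | I/C=C(\C)C[C@H](O)/C=C(/C)C[C@H](O[Si](C)(C)C(C)(C)C)c1coc([Si](C)(C)C(C)(C)C)c1CO | intermediate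
17 | {4-[(1S,3Z,5S,7E)-5-acetoxy-1-(TBS-oxy)-8-iodo-3,7-dimethylocta-3,7-dien-1-yl]-2-TBS-furan-3-yl}methyl acetate | I/C=C(\C)C[C@H](OC(C)=O)/C=C(/C)C[C@H](O[Si](C)(C)C(C)(C)C)c1coc([Si](C)(C)C(C)(C)C)c1COC(C)=O | intermediate
18 | furan endoperoxide of 17 (2,3,7-trioxabicyclo[2.2.1]hept-5-ene; O–O across C12 and C6) | I/C=C(\C)C[C@H](OC(C)=O)/C=C(/C)C[C@H](O[Si](C)(C)C(C)(C)C)C1=C(COC(C)=O)C2(OOC1O2)[Si](C)(C)C(C)(C)C | intermediate
19 | 3-(acetoxymethyl)-4-[(1S,3Z,5S,7E)-5-acetoxy-1-(TBS-oxy)-8-iodo-3,7-dimethylocta-3,7-dien-1-yl]-5-hydroxyfuran-2(5H)-one (lactol epimers) | I/C=C(\C)C[C@H](OC(C)=O)/C=C(/C)C[C@H](O[Si](C)(C)C(C)(C)C)C1=C(COC(C)=O)C(=O)OC1O | intermediate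
20 | (2S,6R,8S)-2,13-diacetoxy-6-hydroxy-8-(TBS-oxy)germacra-1(10)Z,4E,7(11)-trien-12-oic acid (CO2H cis to C6) | CC(C)(C)[Si](C)(C)O[C@H]1C/C(C)=C\[C@@H](OC(C)=O)C/C(C)=C/[C@@H](O)/C1=C(/COC(C)=O)C(=O)O | intermediate
21 | (2S,6R,8S)-2,13-diacetoxy-8-(TBS-oxy)germacra-1(10)Z,4E,7(11)-trien-12,6-olide | CC(C)(C)[Si](C)(C)O[C@H]1C/C(C)=C\[C@@H](OC(C)=O)C/C(C)=C/[C@H]2OC(=O)C(COC(C)=O)=C12 | intermediate
22 | (2S,6R,8S)-2,13-diacetoxy-8-hydroxygermacra-1(10)Z,4E,7(11)-trien-12,6-olide | O[C@H]1C/C(C)=C\[C@@H](OC(C)=O)C/C(C)=C/[C@H]2OC(=O)C(COC(C)=O)=C12 | intermediate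
23 | (2S,6R,8S)-2,13-diacetoxy-8-(methacryloyloxy)germacra-1(10)Z,4E,7(11)-trien-12,6-olide | C=C(C)C(=O)O[C@H]1C/C(C)=C\[C@@H](OC(C)=O)C/C(C)=C/[C@H]2OC(=O)C(COC(C)=O)=C12 | intermediate
24 | (2S,4R,5R,6S,8S)-2,13-diacetoxy-4,5-epoxy-8-(methacryloyloxy)germacra-1(10)Z,7(11)-dien-12,6-olide (CNP0268364.3) | C=C(C)C(=O)O[C@H]1C/C(C)=C\[C@@H](OC(C)=O)C[C@@]2(C)O[C@@H]2[C@H]2OC(=O)C(COC(C)=O)=C12 | target

## Step count and risks

Total steps: 15. Longest linear sequence: 15 (fully linear from 1; 6 is bought).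

Three steps most likely to fail:

**Step 12** (Ni/Cr closure onto the lactol). The risks are the acidic pseudo-acid, possible Cr(II) reduction of the ring-opened ene-dicarbonyl, ring strain, and the C6 facial outcome, which rests on a conformational argument only. The fallback sets out from 19 and comes back at 21. The carboxylate of the ring-opened tautomer is methylated (MeI, KHCO3, DMF) to give the open-chain methyl (2Z)-4-oxobut-2-enoate F1, a true aldehyde. This is cyclised under catalytic asymmetric Ni/Cr conditions (CrCl2 cat., chiral oxazoline–sulfonamide ligand, NiCl2·DMP, Mn, Cp2ZrCl2, LiCl, MeCN), so that the catalyst rather than the substrate selects the Re face. The chromium alkoxide then displaces methoxide from the cis ester and gives 21.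

**Step 15** (site and face of the epoxidation). Both trisubstituted olefins carry an allylic acyloxy group, and the outcome is argued from ring strain and analogy, not from data on this ring system. The fallback sets out from 23 and comes back at 24 without a new intermediate. Substrate-controlled peracid delivery is replaced by catalyst-controlled dioxirane transfer with the D-fructose-derived Shi ketone (Oxone, K2CO3 buffer, MeCN–dimethoxymethane–H2O, 0 °C). Its spiro transition state favours trans-configured trisubstituted olefins and, by the usual model, delivers the 4R,5R oxirane; the enantiomeric ketone is available if the sense has to be reversed.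

**Step 7** (iron-catalysed methylmagnesiation next to a second alkyne; it follows step 6, a propargylation of an ynal that is itself little precedented). The fallback sets out from 8 and comes back at 13, replacing steps 5 to 7. The alkyne is lithiated and acylated with methyl chloroformate to give the ynoate F2. Syn-addition of Me2CuLi (THF, −78 °C, quench at −78 °C) gives the (2Z)-3-methyl enoate F3, with the chain and the ester cis. DIBAL-H reduces this to the (Z)-allylic alcohol F4, and MnO2 gives the (Z)-enal F5. Phosphoric-acid-catalysed propargylation of F5 with 6 ((S)-TRIP, Si face) then gives 13.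

## Further compounds

F1 | step 12 | methyl (2Z)-2-(acetoxymethyl)-3-[(1S,3Z,5S,7E)-5-acetoxy-1-(TBS-oxy)-8-iodo-3,7-dimethylocta-3,7-dien-1-yl]-4-oxobut-2-enoate | I/C=C(\C)C[C@H](OC(C)=O)/C=C(/C)C[C@H](O[Si](C)(C)C(C)(C)C)/C(C=O)=C(\COC(C)=O)C(=O)OC
F0 | step 15 | none | none
F2 | step 7 | methyl (5S)-5-(TBS-oxy)-5-[5-TBS-4-(TBS-oxymethyl)furan-3-yl]pent-2-ynoate | COC(=O)C#CC[C@H](O[Si](C)(C)C(C)(C)C)c1coc([Si](C)(C)C(C)(C)C)c1CO[Si](C)(C)C(C)(C)C
F3 | step 7 | methyl (2Z,5S)-5-(TBS-oxy)-5-[5-TBS-4-(TBS-oxymethyl)furan-3-yl]-3-methylpent-2-enoate | COC(=O)/C=C(/C)C[C@H](O[Si](C)(C)C(C)(C)C)c1coc([Si](C)(C)C(C)(C)C)c1CO[Si](C)(C)C(C)(C)C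
F4 | step 7 | (2Z,5S)-5-(TBS-oxy)-5-[5-TBS-4-(TBS-oxymethyl)furan-3-yl]-3-methylpent-2-en-1-ol | OC/C=C(/C)C[C@H](O[Si](C)(C)C(C)(C)C)c1coc([Si](C)(C)C(C)(C)C)c1CO[Si](C)(C)C(C)(C)C
F5 | step 7 | (2Z,5S)-5-(TBS-oxy)-5-[5-TBS-4-(TBS-oxymethyl)furan-3-yl]-3-methylpent-2-enal | O=C/C=C(/C)C[C@H](O[Si](C)(C)C(C)(C)C)c1coc([Si](C)(C)C(C)(C)C)c1CO[Si](C)(C)C(C)(C)C
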